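## Retrosynthetic overview
1. The C3–CH2Ar bond is cut back to the enolate of the β-[aryl(hydroxy)methyl]-γ-butyrolactone and an O-benzyl vanillyl bromide (trans alkylation sets C3). The phenol is freed last.
2. That hydroxy lactone comes from a cis-fused γ-lactone/isoxazolidine bicycle by reductive excision of nitrogen (N–O first, then Cα–N). Nitrogen only carries the benzylic oxygen and the chiral auxiliary.
3. The bicycle comes from an intramolecular nitrone–alkene [3+2] of the glyoxylate-nitrone ester of (E)-3,4-dimethoxycinnamyl alcohol. C3–C4 and C7'–O form suprafacially, which fixes C4 and C7'.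
4. Ring order: lactone and isoxazolidine close together in that one event. The isoxazolidine is opened afterwards, the lactone is kept, and no further ring is made.

Assumption: 1, 2 (50 % solution in toluene), 3 (sold as the oxalate, free-based with aq NaHCO3 before use) and 9 are bought. C7' is the carbinol carbon (lignan numbering).

## Route

Step 1
Reactants: 1 (E)-3-(3,4-dimethoxyphenyl)prop-2-en-1-ol; 2 ethyl glyoxylate; 3 (S)-N-(1-phenylethyl)hydroxylamine
Product: 6 (3S,3aR,6aS)-3-(3,4-dimethoxyphenyl)-1-[(S)-1-phenylethyl]tetrahydrofuro[3,4-c]isoxazol-6-one (cis-fused; numbering N1 O2 C3 C3a C4 O5 C6 C6a), via ethyl ester nitrone 4 (not isolated), via cinnamyl ester nitrone 5 (not isolated)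
Conditions: 2 + 3, 4 Å MS, toluene, rt, 1 h; then 1, Ti(OiPr)4 (20 mol %), 80 °C, 24 h; SiO2 separation of the two diastereomers
Reagents that add atoms: none
Why: Nitrone condensation, Ti(IV)-catalysed transesterification and intramolecular nitrone–olefin 1,3-dipolar cycloaddition run in tandem: the three-atom ester tether enforces the fused regiochemistry (nitrone C to the future C4, nitrone O to the benzylic carbon) and the cis ring fusion, the suprafacial addition turns the E geometry into the aryl/CH2O trans relationship (the 4R,7'S relative configuration of the target), and the (S)-1-phenylethyl group makes the two alkene-face adducts diastereomers, of which 6 is separated from its (3R,3aS,6aR) isomer.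

Step 2
Reactants: 6 cis-fused lactone/isoxazolidine
Product: 8 (4R)-4-[(S)-(3,4-dimethoxyphenyl)(hydroxy)methyl]dihydrofuran-2(3H)-one, via amino alcohol 7 (not isolated)
Conditions: SmI2 (9 equiv), THF–HMPA (10:1), MeOH (10 equiv), 0 °C → rt; Rochelle salt work-up, dilute citric acid wash
Reagents that add atoms: none
Why: Proposed new method: this is a one-flask union of two known SmI2 reductions, in which two electrons first break the weak N–O bond of the isoxazolidine (known reductive N–O cleavage, giving 7 with the free 7'-OH) and HMPA-activated SmI2 then delivers two more electrons to the lactone carbonyl so that the α-amino group leaves and MeOH protonates the samarium enolate (closest precedent: SmI2–HMPA reductive α-deamination of α-amino esters and ketones), with C4 and C7' as spectators and the C3 centre deliberately erased.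

Step 3
Reactants: 9 4-(benzyloxy)-3-methoxybenzyl alcohol
Product: 10 4-(benzyloxy)-3-methoxybenzyl bromide
Conditions: PBr3 (0.4 equiv), Et2O, 0 °C, 1 h; used crude
Reagents that add atoms: phosphorus tribromide, BrP(Br)Br
Why: SN2 bromination of a primary benzylic alcohol through its phosphite ester (PBr3 bromination), with no stereocentre involved and the aryl benzyl ether stable at 0 °C.

Step 4
Reactants: 8 hydroxy lactone; 10 benzylic bromide
Product: 12 (3R,4R)-3-[4-(benzyloxy)-3-methoxybenzyl]-4-[(S)-(3,4-dimethoxyphenyl)(hydroxy)methyl]dihydrofuran-2(3H)-one, via dilithio dianion 11 (not isolated)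
Conditions: 8 added to LDA (2.2 equiv), THF, −78 °C, 45 min; 10 (1.1 equiv), −78 → −45 °C; AcOH quench at −78 °C
Reagents that add atoms: none
Why: Alkoxide–enolate dianion alkylation (SN2 on the benzylic bromide), in which the enolate carbon is far more nucleophilic than the hindered lithium alkoxide and the bromide approaches the enolate face opposite the bulky C4 substituent, setting C3 as 3R (3,4-trans) as is general for β-substituted γ-butyrolactone enolates in lignan synthesis.

Step 5
Reactants: 12 O-benzyl ether of the target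
Product: 13 (3R,4R)-4-[(S)-(3,4-dimethoxyphenyl)(hydroxy)methyl]-3-(4-hydroxy-3-methoxybenzyl)dihydrofuran-2(3H)-one (target)
Conditions: H2 (1 atm), 10 % Pd/C, EtOAc, rt, stopped after 1 equiv H2
Reagents that add atoms: none
Why: Catalytic hydrogenolysis of the aryl benzyl ether is much faster in neutral EtOAc than C–O cleavage of the un-ionised secondary benzylic alcohol, so no stereocentre is touched.

## Compound list
1 | (E)-3-(3,4-dimethoxyphenyl)prop-2-en-1-ol | COc1ccc(/C=C/CO)cc1OC | starting material
2 | ethyl glyoxylate | CCOC(=O)C=O | starting material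
3 | (S)-N-(1-phenylethyl)hydroxylamine | C[C@H](NO)c1ccccc1 | starting material
4 | C-(ethoxycarbonyl)-N-[(S)-1-phenylethyl]nitrone (E/Z mixture) | CCOC(=O)C=[N+]([O-])[C@@H](C)c1ccccc1 | intermediate
5 | C-{[(E)-3-(3,4-dimethoxyphenyl)allyl]oxycarbonyl}-N-[(S)-1-phenylethyl]nitrone | COc1ccc(/C=C/COC(=O)C=[N+]([O-])[C@@H](C)c2ccccc2)cc1OC | intermediate
6 | (3S,3aR,6aS)-3-(3,4-dimethoxyphenyl)-1-[(S)-1-phenylethyl]tetrahydrofuro[3,4-c]isoxazol-6-one | O=C1OC[C@@H]2[C@@H](c3ccc(OC)c(OC)c3)ON([C@@H](C)c3ccccc3)[C@H]12 | intermediate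
7 | (3S,4R)-4-[(S)-(3,4-dimethoxyphenyl)(hydroxy)methyl]-3-{[(S)-1-phenylethyl]amino}dihydrofuran-2(3H)-one | O=C1OC[C@H]([C@H](O)c2ccc(OC)c(OC)c2)[C@@H]1N[C@@H](C)c1ccccc1 | intermediate
8 | (4R)-4-[(S)-(3,4-dimethoxyphenyl)(hydroxy)methyl]dihydrofuran-2(3H)-one | O=C1OC[C@@H](C1)[C@H](O)c1ccc(OC)c(OC)c1 | intermediate
9 | 4-(benzyloxy)-3-methoxybenzyl alcohol | COc1cc(CO)ccc1OCc1ccccc1 | starting material
10 | 4-(benzyloxy)-3-methoxybenzyl bromide | COc1cc(CBr)ccc1OCc1ccccc1 | intermediate
11 | dilithium alkoxide/enolate of 8 | [Li]OC1=C[C@H](CO1)[C@H](O[Li])c1ccc(OC)c(OC)c1 | intermediate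
12 | (3R,4R)-3-[4-(benzyloxy)-3-methoxybenzyl]-4-[(S)-(3,4-dimethoxyphenyl)(hydroxy)methyl]dihydrofuran-2(3H)-one | COc1cc(C[C@H]2C(=O)OC[C@@H]2[C@H](O)c2ccc(OC)c(OC)c2)ccc1OCc1ccccc1 | intermediate
13 | (3R,4R)-4-[(S)-(3,4-dimethoxyphenyl)(hydroxy)methyl]-3-(4-hydroxy-3-methoxybenzyl)dihydrofuran-2(3H)-one | COc1cc(C[C@H]2C(=O)OC[C@@H]2[C@H](O)c2ccc(OC)c(OC)c2)ccc1O | target

## Step count and risks
Total steps: 5. Longest linear sequence: 4 (steps 1, 2, 4, 5).

**Step 1.** The ester-tethered cycloaddition has close precedent. The weak point is the 1-phenylethyl group, which is a poor face controller: I expect a low ratio, its sense is not secured, and the two adducts may be hard to separate.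

The fallback sets out from 1 and 2 and comes back at 8. It drops the auxiliary and obtains the enantiomer by resolution.
- 2 is condensed with N-benzylhydroxylamine to C-(ethoxycarbonyl)-N-benzylnitrone F1.
- Ti(OiPr)4 exchange with 1 gives the cinnamyl ester N-benzylnitrone F2.
- F2 cyclises to the racemic cis-fused N-benzyl cycloadduct F3.
- The enantiomers of F3 are separated by preparative chiral SFC.
- The (3S,3aR,6aS) enantiomer is reduced with SmI2–HMPA–MeOH through the N-benzyl amino alcohol F4 to 8.

**Step 2.** N–O cleavage is safe, but the second reduction (Cα–N) may stall at 7.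

The fallback sets out from 6 and comes back at 8. It replaces the two-electron expulsion by a radical hydrodeamination.
- SmI2 without HMPA stops at 7, which is isolated.
- H2 over Pd(OH)2/C in MeOH removes the 1-phenylethyl group to give the primary α-amino lactone F5.
- 2,4,6-Triphenylpyrylium tetrafluoroborate in EtOH converts F5 into the Katritzky pyridinium salt F6.
- Blue-light irradiation of F6 with Hantzsch ester generates the α-lactonyl radical, which abstracts hydrogen to give 8.

**Step 4.** The free lithium alkoxide may be O-benzylated or may attack the lactone (translactonisation to the 5-aryl lactone) before the quench.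

The fallback sets out from 8 and comes back at 12. It works with a mono-anion of a protected substrate.
- TBSCl and imidazole in DMF give the silyl ether F7.
- LiHMDS and then 10 at −78 °C give the trans-alkylated silyl ether F8.
- TBAF buffered with AcOH at 0 °C frees the carbinol to give 12.

## Further compounds
F1 | step 1 | C-(ethoxycarbonyl)-N-benzylnitrone | CCOC(=O)C=[N+]([O-])Cc1ccccc1
F2 | step 1 | C-{[(E)-3-(3,4-dimethoxyphenyl)allyl]oxycarbonyl}-N-benzylnitrone | COc1ccc(/C=C/COC(=O)C=[N+]([O-])Cc2ccccc2)cc1OC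
F3 | step 1 | 1-benzyl-3-(3,4-dimethoxyphenyl)tetrahydrofuro[3,4-c]isoxazol-6-one, formed racemic, (3S,3aR,6aS) enantiomer drawn | O=C1OC[C@@H]2[C@@H](c3ccc(OC)c(OC)c3)ON(Cc3ccccc3)[C@H]12
F4 | step 1 | (3S,4R)-3-(benzylamino)-4-[(S)-(3,4-dimethoxyphenyl)(hydroxy)methyl]dihydrofuran-2(3H)-one | O=C1OC[C@H]([C@H](O)c2ccc(OC)c(OC)c2)[C@@H]1NCc1ccccc1
F5 | step 2 | (3S,4R)-3-amino-4-[(S)-(3,4-dimethoxyphenyl)(hydroxy)methyl]dihydrofuran-2(3H)-one | O=C1OC[C@H]([C@H](O)c2ccc(OC)c(OC)c2)[C@@H]1N
F6 | step 2 | 1-{(3S,4R)-4-[(S)-(3,4-dimethoxyphenyl)(hydroxy)methyl]-2-oxotetrahydrofuran-3-yl}-2,4,6-triphenylpyridinium tetrafluoroborate | O=C1OC[C@H]([C@H](O)c2ccc(OC)c(OC)c2)[C@@H]1[n+]3c(-c4ccccc4)cc(-c4ccccc4)cc3-c5ccccc5.F[B-](F)(F)F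
F7 | step 4 | (4R)-4-[(S)-(tert-butyldimethylsilyloxy)(3,4-dimethoxyphenyl)methyl]dihydrofuran-2(3H)-one | O=C1OC[C@@H](C1)[C@H](O[Si](C)(C)C(C)(C)C)c1ccc(OC)c(OC)c1
F8 | step 4 | (3R,4R)-3-[4-(benzyloxy)-3-methoxybenzyl]-4-[(S)-(tert-butyldimethylsilyloxy)(3,4-dimethoxyphenyl)methyl]dihydrofuran-2(3H)-one | COc1cc(C[C@H]2C(=O)OC[C@@H]2[C@H](O[Si](C)(C)C(C)(C)C)c2ccc(OC)c(OC)c2)ccc1OCc1ccccc1
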